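The readings are calculated on assumed constants, noise included.

Colleague, you asked for a quick number and guessed that pushing the excess to 98% would cost much of the right-handed substrate. I reckoned it from the two earlier runs.

| flask | left-handed substrate | right-handed substrate | reagent | precatalyst | remark | time |
|---|---|---|---|---|---|---|
| Wednesday's | 1 M | 1 M | 1.1 M | 18 mM | run made earlier |  |
| Sunday's | 1 M | 1 M | 1.1 M | 29 mM | run made earlier |  |
| flask | 1.0 M | 1.0 M | 1.10 M | 13 mM |  | 4.0 min |

| run | time / min | right-handed substrate / % | left-handed substrate / % |
|---|---|---|---|
| Wednesday's | 0.667 | 47 | 12 |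
| Wednesday's | 1.33 | 47 | 1 |
| Wednesday's | 2.00 | 50 | 0 |
| Wednesday's | 3.00 | 51 | 3 |
| Wednesday's | 4.00 | 49 | 3 |
| Wednesday's | 5.00 | 50 | 2 |
| Sunday's | 0.417 | 50 | 20 |
| Sunday's | 0.667 | 49 | 8 |
| Sunday's | 0.833 | 49 | 4 |
| Sunday's | 1.33 | 49 | 0 |
| Sunday's | 2.00 | 46 | 0 |
| Sunday's | 3.00 | 52 | 0 |
| Sunday's | 5.00 | 46 | 0 |

(readings scatter by 2 percentage points)

- whether the excess of right-handed substrate over left-handed substrate among what is left of the two reaches 98% by 4.0 min (no / yes)
- the highest excess of right-handed substrate over left-handed substrate among what is left of the two up to 4.0 min

- free catalyst is single-handed; left-handed substrate and right-handed substrate are mirror images of each other, charged as a racemate, each of them at the stated concentration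

I divided the loss rate of the left-handed substrate by that of the right-handed one. I assumed each loss followed its own substrate with the same catalyst, so time and catalyst dropped out. What stayed was the selectivity factor, the logarithm of the left-handed fraction remaining over the logarithm of the right-handed fraction remaining. Sunday's readings at 0.667 min gave 90.7. That was a rough reading, since the right-handed drop of 1 percentage point lay within the scatter of 2 points.

The wanted excess meant left-handed substrate at 1.01% of the right-handed. So the factor put the right-handed substrate at 47.5% of both charged at that point, and your worry looked small.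

Time was the other question. That excess meant about 0.480% of both charged as left-handed substrate. Wednesday's run fell from 12% at 0.667 min to 1% at 1.33 min, a rough 3.75 min⁻¹, and carried on at that rate it came to 0.480% at 1.53 min. I assumed time went inversely with the precatalyst charge, which gave 2.11 min for the 13 mM flask, less than 4.0 min. Wednesday's run read 0% at 2.00 min before its late 3%, 3% and 2%, with a scatter of 2 points, so I read no stall into them. I committed to yes.

The forecast differed from my reckoning and said no, with a top of 76%: “That hints the catalyst dies and conversion stalls at a level set by loading”.

The flask answered yes, with a top of >99.9%.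

    free catalyst + left-handed substrate ⇌ catalyst intermediate A (K = 4.30 M⁻¹, k = 662 M⁻¹ s⁻¹)
    free catalyst + right-handed substrate ⇌ catalyst intermediate B (K = 0.360 M⁻¹, k = 622 M⁻¹ s⁻¹)
    reagent + catalyst intermediate A → free catalyst + left-handed product (k = 16.0 M⁻¹ s⁻¹)
    reagent + catalyst intermediate B → free catalyst + right-handed product (k = 0.613 M⁻¹ s⁻¹)
    precatalyst → free catalyst (k = 0.00832 s⁻¹)
    left-handed product ⇌ right-handed product (k = 0.0612 s⁻¹)
    reagent → decomposition product (k = 1.00 × 10⁻⁴ s⁻¹)

The excess in the flask reached 98% at 2.20 min, with 49.1% of both charged left as right-handed substrate, where the factor had given 47.5%. On Wednesday's run, the left-handed reading of 1% at 1.33 min gave through the same factor 47.9% right-handed substrate, and the reading there was 47%.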